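**Plan**

- Retrosynthesis: the three phenols are unmasked last. Before that both vinyl–C(quaternary) bonds are cut (back to tertiary boronic esters), then both C(quaternary)–CH2 bonds to the (3E)-4,8-dimethylnona-3,7-dienyl (homogeranyl) chains. The two benzylic C–O bonds are then traced to carbonyl groups and the diaryl ether C–O bond is cut last.
- Enabling feature: each quaternary carbon is benzylic (on ring A para to the ether oxygen, on ring B meta to it), bears a methyl group and is bonded to the first CH2 of its chain. It therefore maps onto an Ar–CH(CH3)–O carbamate carbon whose hydrogen is acidified by the ring and the carbamate. The two such carbons sit on different rings, insulated by the ether oxygen, so both can be alkylated in one operation.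
- Forward, part 1: ring B (3',4',5'-trihydroxyacetophenone as its acetonide) is joined to ring A (4-fluoro-3-methoxybenzonitrile) by SNAr and the protecting groups are exchanged for TIPS ethers. The ring B ketone is reduced, the ring A nitrile is turned into the second acetyl group and reduced with the enantiomeric catalyst, and the diol is bis-carbamoylated.
- Forward, part 2: both chains are attached at once by double lithiation–borylation with homogeranyl pinacol boronate (one step from geranyl bromide). Both boron atoms are exchanged for vinyl by Zweifel olefination and fluoride frees the phenols. No ring of the target is formed in the route; the only ring made is the temporary acetonide.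
- Stereochemistry: two CBS reductions of opposite sense set S at the ring B carbinol and R at the ring A carbinol. Each is relayed stereospecifically (retentive lithiation and borylation, invertive 1,2-shift, retentive Zweifel step) to the S and R quaternary carbons. Both E olefins come from geranyl bromide.

Key step: step 10

Remark: ring A is the 3-hydroxy-4-aryloxyphenyl ring and ring B the 3-aryloxy-4,5-dihydroxyphenyl ring; the target is read as R at the ring A quaternary carbon, S at the ring B one, both chain olefins E.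
Remark: the two carbinol carbons need locally opposite configurations, so two acetyl groups could not be told apart after ether formation; ring A therefore carries a nitrile as latent acetyl until the ring B carbinol is set, and TIPS ethers are chosen because they tolerate Grignard reagents, sec-BuLi and methoxide.

**Route**

Step 1
Reactants: 1 3',4',5'-trihydroxyacetophenone
Product: 2 1-(7-hydroxy-2,2-dimethyl-1,3-benzodioxol-5-yl)ethan-1-one
Conditions: Me2C(OMe)2, p-TsOH·H2O (cat.), toluene, reflux, MeOH removed over 4 Å sieves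
Reagents that add atoms: 2,2-dimethoxypropane COC(C)(C)OC
Why: Acid-catalysed transketalisation (acetonide formation) can bridge only two adjacent hydroxyls, and the 3,4- and 4,5-pairs are equivalent by symmetry, so one mono-phenol with its free OH meta to the acetyl group should result.

Step 2
Reactants: 2 1-(7-hydroxy-2,2-dimethyl-1,3-benzodioxol-5-yl)ethan-1-one; 3 4-fluoro-3-methoxybenzonitrile
Product: 4 4-[(6-acetyl-2,2-dimethyl-1,3-benzodioxol-4-yl)oxy]-3-methoxybenzonitrile
Conditions: K2CO3, DMSO, 90 °C
Reagents that add atoms: none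
Why: Nucleophilic aromatic substitution (SNAr) in which the phenoxide displaces fluoride para to the nitrile, which stabilises the Meisenheimer intermediate, while the acetonide and the ketone tolerate carbonate base.

Step 3
Reactants: 4 4-[(6-acetyl-2,2-dimethyl-1,3-benzodioxol-4-yl)oxy]-3-methoxybenzonitrile
Product: 5 4-(5-acetyl-2,3-dihydroxyphenoxy)-3-hydroxybenzonitrile
Conditions: BBr3, CH2Cl2, −78 °C → rt; then H2O
Reagents that add atoms: none
Why: Lewis-acid ether cleavage with BBr3 should remove the aryl methyl ether and the catechol acetonide in one operation while the diaryl ether, ketone and nitrile stay intact, and it is placed here because no acid-labile benzylic C–O bond exists yet.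

Step 4
Reactants: 5 4-(5-acetyl-2,3-dihydroxyphenoxy)-3-hydroxybenzonitrile
Product: 6 4-[5-acetyl-2,3-bis(triisopropylsilyloxy)phenoxy]-3-(triisopropylsilyloxy)benzonitrile
Conditions: TIPSCl, imidazole, DMAP (cat.), DMF, 40 °C
Reagents that add atoms: triisopropylsilyl chloride CC(C)[Si](Cl)(C(C)C)C(C)C
Why: Standard phenol silylation; the bulky TIPS ethers are expected to survive the later Grignard, sec-BuLi and methoxide steps and to shield the ring positions from lithiation.

Step 5
Reactants: 6 4-[5-acetyl-2,3-bis(triisopropylsilyloxy)phenoxy]-3-(triisopropylsilyloxy)benzonitrile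
Product: 7 4-{5-[(1S)-1-hydroxyethyl]-2,3-bis(triisopropylsilyloxy)phenoxy}-3-(triisopropylsilyloxy)benzonitrile
Conditions: (R)-2-methyl-CBS-oxazaborolidine [(3aR)-1-methyl-3,3-diphenyltetrahydro-1H,3H-pyrrolo[1,2-c][1,3,2]oxazaborole] (20 mol %), BH3·SMe2, THF, −20 °C; then MeOH, aqueous work-up
Reagents that add atoms: none
Why: Corey–Bakshi–Shibata reduction in which the (R)-catalyst delivers hydride to the Re face of the aryl methyl ketone (aryl as the large group) to set the S carbinol on ring B, the nitrile being inert to borane at this temperature.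

Step 6
Reactants: 7 4-{5-[(1S)-1-hydroxyethyl]-2,3-bis(triisopropylsilyloxy)phenoxy}-3-(triisopropylsilyloxy)benzonitrile
Product: 9 1-[4-{5-[(1S)-1-hydroxyethyl]-2,3-bis(triisopropylsilyloxy)phenoxy}-3-(triisopropylsilyloxy)phenyl]ethan-1-one, via magnesium ketimide alkoxide 8 (not isolated)
Conditions: MeMgBr (4 equiv), THF–toluene, 0 → 60 °C; then aq. citric acid, 0 °C → rt
Reagents that add atoms: methylmagnesium bromide C[Mg]Br; water O
Why: Grignard addition to a nitrile stops at the N-magnesio ketimine, which mild acid hydrolyses to the methyl ketone; the first equivalent only deprotonates the carbinol, whose configuration is not touched.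

Step 7
Reactants: 9 1-[4-{5-[(1S)-1-hydroxyethyl]-2,3-bis(triisopropylsilyloxy)phenoxy}-3-(triisopropylsilyloxy)phenyl]ethan-1-one
Product: 10 (1R)-1-[4-{5-[(1S)-1-hydroxyethyl]-2,3-bis(triisopropylsilyloxy)phenoxy}-3-(triisopropylsilyloxy)phenyl]ethan-1-ol
Conditions: (S)-2-methyl-CBS-oxazaborolidine [(3aS)-1-methyl-3,3-diphenyltetrahydro-1H,3H-pyrrolo[1,2-c][1,3,2]oxazaborole] (20 mol %), BH3·SMe2 (extra equivalent for the free OH), THF, −20 °C; then MeOH, aqueous work-up
Reagents that add atoms: none
Why: Second Corey–Bakshi–Shibata reduction, now with the enantiomeric catalyst, which should deliver hydride to the Si face of the ring A ketone and set the R carbinol under reagent control, independent of the remote ring B stereocentre.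

Step 8
Reactants: 10 (1R)-1-[4-{5-[(1S)-1-hydroxyethyl]-2,3-bis(triisopropylsilyloxy)phenoxy}-3-(triisopropylsilyloxy)phenyl]ethan-1-ol
Product: 11 (1R)-1-[4-{5-[(1S)-1-(diisopropylcarbamoyloxy)ethyl]-2,3-bis(triisopropylsilyloxy)phenoxy}-3-(triisopropylsilyloxy)phenyl]ethyl N,N-diisopropylcarbamate
Conditions: iPr2NCOCl, Et3N, CH2Cl2, reflux
Reagents that add atoms: N,N-diisopropylcarbamoyl chloride CC(C)N(C(C)C)C(Cl)=O
Why: O-Carbamoylation of both secondary alcohols under amine base breaks no bond at either stereocentre, so both configurations are retained, and no alkoxide is generated that could move a silyl group.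

Step 9
Reactants: 12 geranyl bromide [(2E)-1-bromo-3,7-dimethylocta-2,6-diene]
Product: 13 homogeranyl pinacol boronate, 2-[(3E)-4,8-dimethylnona-3,7-dien-1-yl]-4,4,5,5-tetramethyl-1,3,2-dioxaborolane
Conditions: CH2(Bpin)2, NaOtBu, THF, rt
Reagents that add atoms: bis(pinacolato)borylmethane CC1(C)OB(CB2OC(C)(C)C(C)(C)O2)OC1(C)C
Why: Deborylative alkylation of a geminal bis(boronate): tert-butoxide adds to one boron and releases an α-boryl carbanion that displaces the primary allylic bromide by SN2 at C1, adding the CH2Bpin unit with the E olefin unchanged.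

Step 10
Reactants: 11 (1R)-1-[4-{5-[(1S)-1-(diisopropylcarbamoyloxy)ethyl]-2,3-bis(triisopropylsilyloxy)phenoxy}-3-(triisopropylsilyloxy)phenyl]ethyl N,N-diisopropylcarbamate; 13 homogeranyl pinacol boronate
Product: 16 bis(tertiary pinacol boronate) in which ring A carries the (2R,5E)-6,10-dimethyl-2-(pinacolboryl)undeca-5,9-dien-2-yl group and ring B its (2S,5E) counterpart, via dilithiated bis(carbamate) 14 (not isolated), via dilithium bis(boronate) complex 15 (not isolated)
Conditions: sec-BuLi (2.6 equiv), Et2O, −78 °C; 13 (3 equiv), −78 °C; MgBr2 in MeOH, −78 °C → rt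
Reagents that add atoms: none
Why: sec-BuLi, guided by each carbamate carbonyl, removes the two benzylic hydrogens with retention to give a configurationally stable α-carbamoyloxy benzyllithium on each ring; each carbanion adds to the boron of 13 with retention, and on warming the homogeranyl group shifts from boron to carbon antiperiplanar to the departing carbamate (1,2-metallate rearrangement, inversion at carbon), which forms both C(quaternary)–CH2 bonds. The closest known reaction type is the lithiation–borylation of enantioenriched secondary benzylic carbamates with pinacol boronic esters to give tertiary boronic esters, here run at two independent sites of one molecule. No ring is closed. Each new stereocentre is controlled only by the configuration of its own carbamate carbon (R on ring A gives the R boronate, S on ring B gives the S boronate), so the two sites need not communicate. The step needs benzylic rather than ring lithiation and complete stereospecificity at both carbons: carbamate-directed deprotonation and the bulky TIPS ethers should secure the first, and MgBr2 in MeOH, which speeds the 1,2-shift and protonates any lithiated carbamate released by reversal of boronate formation before it can racemise and re-add, should secure the second.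

Step 11
Reactants: 16 bis(tertiary pinacol boronate)
Product: 19 tris(triisopropylsilyl) ether of the target with the (3R,6E)-3,7,11-trimethyldodeca-1,6,10-trien-3-yl group on ring A and the (3S,6E) group on ring B, via bis(vinylboronate) complex 17 (not isolated), via bis(β-iodoalkyl boronate) 18 (not isolated)
Conditions: CH2=CHMgBr, THF, rt; I2, MeOH, −78 °C; NaOMe, MeOH, −78 → 0 °C; aq. Na2S2O3
Reagents that add atoms: vinylmagnesium bromide C=C[Mg]Br
Why: Zweifel olefination: vinyl adds to each boron, iodine activates the vinyl group and triggers 1,2-migration of the tertiary carbon with retention, and methoxide-induced anti elimination of boron and iodide leaves a vinyl group on each quaternary carbon with its configuration unchanged.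

Step 12
Reactants: 19 tris(triisopropylsilyl) ether of the target
Product: 20 3-{2-hydroxy-4-[(3R,6E)-3,7,11-trimethyldodeca-1,6,10-trien-3-yl]phenoxy}-5-[(3S,6E)-3,7,11-trimethyldodeca-1,6,10-trien-3-yl]benzene-1,2-diol (CNP0230356.1)
Conditions: Bu4NF, AcOH, THF, 0 °C, under argon
Reagents that add atoms: none
Why: Fluoride-mediated desilylation of aryl silyl ethers, buffered with acetic acid and kept oxygen-free so that the liberated catechol is not oxidised and the olefins and quaternary carbons are untouched.

**Compound list**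

1 | 3',4',5'-trihydroxyacetophenone | CC(=O)c1cc(O)c(O)c(O)c1 | starting material
2 | 1-(7-hydroxy-2,2-dimethyl-1,3-benzodioxol-5-yl)ethan-1-one | CC(=O)c1cc(O)c2OC(C)(C)Oc2c1 | intermediate
3 | 4-fluoro-3-methoxybenzonitrile | COc1cc(C#N)ccc1F | starting material
4 | 4-[(6-acetyl-2,2-dimethyl-1,3-benzodioxol-4-yl)oxy]-3-methoxybenzonitrile | N#Cc1ccc(Oc2cc(C(C)=O)cc3OC(C)(C)Oc23)c(OC)c1 | intermediate
5 | 4-(5-acetyl-2,3-dihydroxyphenoxy)-3-hydroxybenzonitrile | N#Cc1ccc(Oc2cc(C(C)=O)cc(O)c2O)c(O)c1 | intermediate
6 | 4-[5-acetyl-2,3-bis(triisopropylsilyloxy)phenoxy]-3-(triisopropylsilyloxy)benzonitrile | N#Cc1ccc(Oc2cc(C(C)=O)cc(O[Si](C(C)C)(C(C)C)C(C)C)c2O[Si](C(C)C)(C(C)C)C(C)C)c(O[Si](C(C)C)(C(C)C)C(C)C)c1 | intermediate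
7 | 4-{5-[(1S)-1-hydroxyethyl]-2,3-bis(triisopropylsilyloxy)phenoxy}-3-(triisopropylsilyloxy)benzonitrile | N#Cc1ccc(Oc2cc([C@H](C)O)cc(O[Si](C(C)C)(C(C)C)C(C)C)c2O[Si](C(C)C)(C(C)C)C(C)C)c(O[Si](C(C)C)(C(C)C)C(C)C)c1 | intermediate
8 | magnesium ketimide alkoxide: N-bromomagnesio ketimine of 9 with the ring B carbinol (S) as its bromomagnesium alkoxide | CC(=N[Mg]Br)c1ccc(Oc2cc([C@H](C)O[Mg]Br)cc(O[Si](C(C)C)(C(C)C)C(C)C)c2O[Si](C(C)C)(C(C)C)C(C)C)c(O[Si](C(C)C)(C(C)C)C(C)C)c1 | intermediate (not isolated)
9 | 1-[4-{5-[(1S)-1-hydroxyethyl]-2,3-bis(triisopropylsilyloxy)phenoxy}-3-(triisopropylsilyloxy)phenyl]ethan-1-one | CC(=O)c1ccc(Oc2cc([C@H](C)O)cc(O[Si](C(C)C)(C(C)C)C(C)C)c2O[Si](C(C)C)(C(C)C)C(C)C)c(O[Si](C(C)C)(C(C)C)C(C)C)c1 | intermediate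
10 | (1R)-1-[4-{5-[(1S)-1-hydroxyethyl]-2,3-bis(triisopropylsilyloxy)phenoxy}-3-(triisopropylsilyloxy)phenyl]ethan-1-ol | C[C@@H](O)c1ccc(Oc2cc([C@H](C)O)cc(O[Si](C(C)C)(C(C)C)C(C)C)c2O[Si](C(C)C)(C(C)C)C(C)C)c(O[Si](C(C)C)(C(C)C)C(C)C)c1 | intermediate
11 | bis(N,N-diisopropylcarbamate) of 10 (R at the ring A carbamate carbon, S at the ring B one) | C[C@@H](OC(=O)N(C(C)C)C(C)C)c1ccc(Oc2cc([C@H](C)OC(=O)N(C(C)C)C(C)C)cc(O[Si](C(C)C)(C(C)C)C(C)C)c2O[Si](C(C)C)(C(C)C)C(C)C)c(O[Si](C(C)C)(C(C)C)C(C)C)c1 | intermediate
12 | geranyl bromide, (2E)-1-bromo-3,7-dimethylocta-2,6-diene | CC(C)=CCC/C(C)=C/CBr | starting material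
13 | homogeranyl pinacol boronate, 2-[(3E)-4,8-dimethylnona-3,7-dien-1-yl]-4,4,5,5-tetramethyl-1,3,2-dioxaborolane | CC(C)=CCC/C(C)=C/CCB1OC(C)(C)C(C)(C)O1 | intermediate
14 | dilithiated bis(carbamate): 11 with lithium in place of each benzylic hydrogen (R at ring A, S at ring B) | C[C@@]([Li])(OC(=O)N(C(C)C)C(C)C)c1ccc(Oc2cc([C@]([Li])(C)OC(=O)N(C(C)C)C(C)C)cc(O[Si](C(C)C)(C(C)C)C(C)C)c2O[Si](C(C)C)(C(C)C)C(C)C)c(O[Si](C(C)C)(C(C)C)C(C)C)c1 | intermediate (not isolated)
15 | dilithium bis(boronate) complex: each benzylic carbon bonded to a tetracoordinate boron carrying pinacol and the homogeranyl group (R at ring A, S at ring B) | [Li+].[Li+].C[C@@]([B-]3(CC/C=C(\C)CCC=C(C)C)OC(C)(C)C(C)(C)O3)(OC(=O)N(C(C)C)C(C)C)c1ccc(Oc2cc([C@]([B-]4(CC/C=C(\C)CCC=C(C)C)OC(C)(C)C(C)(C)O4)(C)OC(=O)N(C(C)C)C(C)C)cc(O[Si](C(C)C)(C(C)C)C(C)C)c2O[Si](C(C)C)(C(C)C)C(C)C)c(O[Si](C(C)C)(C(C)C)C(C)C)c1 | intermediate (not isolated)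
16 | bis(tertiary pinacol boronate): ring A bears (2R,5E)-6,10-dimethyl-2-(pinacolboryl)undeca-5,9-dien-2-yl, ring B the (2S,5E) group; three TIPS ethers | CC1(C)OB(OC1(C)C)[C@@](C)(CC/C=C(\C)CCC=C(C)C)c1ccc(Oc2cc([C@](C)(B3OC(C)(C)C(C)(C)O3)CC/C=C(\C)CCC=C(C)C)cc(O[Si](C(C)C)(C(C)C)C(C)C)c2O[Si](C(C)C)(C(C)C)C(C)C)c(O[Si](C(C)C)(C(C)C)C(C)C)c1 | intermediate
17 | bis(vinylboronate) complex of 16 (bromomagnesium counter-ions; R at ring A, S at ring B) | Br[Mg+].Br[Mg+].C=C[B-]1(OC(C)(C)C(C)(C)O1)[C@@](C)(CC/C=C(\C)CCC=C(C)C)c1ccc(Oc2cc([C@](C)([B-]3(C=C)OC(C)(C)C(C)(C)O3)CC/C=C(\C)CCC=C(C)C)cc(O[Si](C(C)C)(C(C)C)C(C)C)c2O[Si](C(C)C)(C(C)C)C(C)C)c(O[Si](C(C)C)(C(C)C)C(C)C)c1 | intermediate (not isolated)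
18 | bis(β-iodoalkyl boronate): each quaternary carbon (R at ring A, S at ring B) bonded to CH(Bpin)CH2I, epimers at the CH(B) carbons | ICC(B1OC(C)(C)C(C)(C)O1)[C@@](C)(CC/C=C(\C)CCC=C(C)C)c1ccc(Oc2cc([C@](C)(C(CI)B3OC(C)(C)C(C)(C)O3)CC/C=C(\C)CCC=C(C)C)cc(O[Si](C(C)C)(C(C)C)C(C)C)c2O[Si](C(C)C)(C(C)C)C(C)C)c(O[Si](C(C)C)(C(C)C)C(C)C)c1 | intermediate (not isolated)
19 | tris(triisopropylsilyl) ether of the target ((3R,6E) chain on ring A, (3S,6E) chain on ring B) | C=C[C@@](C)(CC/C=C(\C)CCC=C(C)C)c1ccc(Oc2cc([C@](C)(C=C)CC/C=C(\C)CCC=C(C)C)cc(O[Si](C(C)C)(C(C)C)C(C)C)c2O[Si](C(C)C)(C(C)C)C(C)C)c(O[Si](C(C)C)(C(C)C)C(C)C)c1 | intermediate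
20 | 3-{2-hydroxy-4-[(3R,6E)-3,7,11-trimethyldodeca-1,6,10-trien-3-yl]phenoxy}-5-[(3S,6E)-3,7,11-trimethyldodeca-1,6,10-trien-3-yl]benzene-1,2-diol (CNP0230356.1) | C=C[C@@](C)(CC/C=C(\C)CCC=C(C)C)c1ccc(Oc2cc([C@](C)(C=C)CC/C=C(\C)CCC=C(C)C)cc(O)c2O)c(O)c1 | target

**Step count**

Total: 12 steps. Longest linear sequence: 11 steps (steps 1–8 and 10–12, from 1); the branch to 13 is one step (step 9).

**Steps most likely to fail**

1) Step 10.
- What may go wrong: boronate-complex formation with the hindered pinacol ester may reverse on warming, so that a released lithiated carbamate either racemises before re-adding or is protonated, leaving one site unalkylated. Incomplete lithiation of the second site in a poorly soluble dianion would lead to the same outcome.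
- Fallback (sets out from 11 and 13, rejoins at 19): the boron partner is changed to a less hindered neopentyl glycol ester, whose boronate complexes form irreversibly.
- 13 is cleaved with NaIO4/NH4OAc in aqueous acetone to (3E)-4,8-dimethylnona-3,7-dien-1-ylboronic acid F1.
- F1 is condensed with 2,2-dimethylpropane-1,3-diol (MgSO4, CH2Cl2) to the neopentyl glycol homogeranylboronate F2.
- Doubly lithiated 11 (sec-BuLi, Et2O, −78 °C) is treated with F2 and warmed, which should give the bis(tertiary neopentyl glycol boronate) F3.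
- F3 is taken through the Zweifel conditions of step 11 directly to 19.

2) Step 11.
- What may go wrong: iodine may be consumed by the four trisubstituted olefins or by the electron-rich rings, or vinyl transfer to the two crowded tertiary boron atoms may stay incomplete, leading to mono-vinylated or iodinated material.
- Fallback (sets out from 16, rejoins at 19): the vinyl groups are built stepwise without iodine.
- Matteson homologation of 16 with LiCH2Cl (BrCH2Cl, n-BuLi, THF, −78 °C → rt; the tertiary carbon migrates with retention) should give the bis(homologated primary pinacol boronate) F4.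
- Oxidation with NaBO3·4H2O in THF–H2O gives the bis(primary alcohol) F5.
- Dess–Martin oxidation gives the dialdehyde F6, whose α-carbons are quaternary and cannot epimerise.
- Wittig methylenation (Ph3PCH3Br, KOtBu, THF) then leads to 19.

3) Step 6.
- What may go wrong: addition of the Grignard reagent to an electron-rich nitrile that already carries a magnesium alkoxide may be slow, and forcing it may cause loss or migration of silyl groups or incomplete hydrolysis of the ketimine.
- Fallback (sets out from 7, rejoins at 10, bypassing 9): the nitrile is reduced with iBu2AlH (toluene, −78 °C; aqueous potassium sodium tartrate) to 4-{5-[(1S)-1-hydroxyethyl]-2,3-bis(triisopropylsilyloxy)phenoxy}-3-(triisopropylsilyloxy)benzaldehyde F7.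
- The methyl group is then introduced by catalytic enantioselective addition of Me2Zn (Ti(OiPr)4, catalytic (1S,2S)-N,N′-bis(trifluoromethanesulfonyl)cyclohexane-1,2-diamine, toluene, −20 °C). The ligand antipode is the one expected, by analogy with simple benzaldehydes, to give the R carbinol, and this should lead directly to 10.

**Further compounds**

F1 | step 10 | (3E)-4,8-dimethylnona-3,7-dien-1-ylboronic acid | CC(C)=CCC/C(C)=C/CCB(O)O
F2 | step 10 | neopentyl glycol homogeranylboronate, 2-[(3E)-4,8-dimethylnona-3,7-dien-1-yl]-5,5-dimethyl-1,3,2-dioxaborinane | CC(C)=CCC/C(C)=C/CCB1OCC(C)(C)CO1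
F3 | step 10 | bis(tertiary neopentyl glycol boronate), analogue of 16 (R at ring A, S at ring B) | CC1(C)COB(OC1)[C@@](C)(CC/C=C(\C)CCC=C(C)C)c1ccc(Oc2cc([C@](C)(B3OCC(C)(C)CO3)CC/C=C(\C)CCC=C(C)C)cc(O[Si](C(C)C)(C(C)C)C(C)C)c2O[Si](C(C)C)(C(C)C)C(C)C)c(O[Si](C(C)C)(C(C)C)C(C)C)c1
F4 | step 11 | bis(homologated primary pinacol boronate): CH2Bpin on each quaternary carbon, spatial arrangement of 16 kept (descriptors S at ring A, R at ring B) | CC1(C)OB(OC1(C)C)C[C@@](C)(CC/C=C(\C)CCC=C(C)C)c1ccc(Oc2cc([C@](C)(CB3OC(C)(C)C(C)(C)O3)CC/C=C(\C)CCC=C(C)C)cc(O[Si](C(C)C)(C(C)C)C(C)C)c2O[Si](C(C)C)(C(C)C)C(C)C)c(O[Si](C(C)C)(C(C)C)C(C)C)c1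
F5 | step 11 | bis(primary alcohol): CH2OH on each quaternary carbon (S at ring A, R at ring B) | OC[C@@](C)(CC/C=C(\C)CCC=C(C)C)c1ccc(Oc2cc([C@](C)(CO)CC/C=C(\C)CCC=C(C)C)cc(O[Si](C(C)C)(C(C)C)C(C)C)c2O[Si](C(C)C)(C(C)C)C(C)C)c(O[Si](C(C)C)(C(C)C)C(C)C)c1
F6 | step 11 | dialdehyde: CHO on each quaternary carbon (S at ring A, R at ring B) | O=C[C@@](C)(CC/C=C(\C)CCC=C(C)C)c1ccc(Oc2cc([C@](C)(C=O)CC/C=C(\C)CCC=C(C)C)cc(O[Si](C(C)C)(C(C)C)C(C)C)c2O[Si](C(C)C)(C(C)C)C(C)C)c(O[Si](C(C)C)(C(C)C)C(C)C)c1
F7 | step 6 | 4-{5-[(1S)-1-hydroxyethyl]-2,3-bis(triisopropylsilyloxy)phenoxy}-3-(triisopropylsilyloxy)benzaldehyde | O=Cc1ccc(Oc2cc([C@H](C)O)cc(O[Si](C(C)C)(C(C)C)C(C)C)c2O[Si](C(C)C)(C(C)C)C(C)C)c(O[Si](C(C)C)(C(C)C)C(C)C)c1
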